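**Plan**

- Numbering: diterpenol C1 (CH2O) to C15. The ring is C10(H)–C11(Me)=C12H–C13H2–C14H2–C15Me2.
- Cuts, in retrosynthetic order: (1) the acyl C–O bond of the arachidonate, (2) ring bond C10–C15, (3) C11–C12, (4) C10=C11. The last cut leads back to the C1–C10 trisnor-aldehyde of (E,E)-farnesol.
- Enabling feature: quaternary C15 sits next to the allylic stereocentre C10. The C11=C12 alkene lies where an allylsilane C10=C11–C12(Si) leaves its double bond after SE2′ attack. C15 is therefore a tertiary cation, C10 the nucleophilic terminus, and a silyl group on C12 a traceless helper.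
- Forward order: farnesol → C10 aldehyde → (Z)-vinyl iodide; 4-methylpent-4-en-1-ol → α-silyl boronic ester → tertiary chloride; Zweifel union at C11–C12; cationic closure of the only ring; desilylation; esterification.
- Stereochemistry: C12 is set by (−)-sparteine-mediated lithiation–borylation and relayed 1,3 to C10 by anti-SE2′ ring closure, which erases C12. Alkene geometries come from farnesol (C2, C6), the stereospecific Zweifel step (C10) and arachidonic acid.

Key step: step 9

Assumption: (2E,6E)-farnesol, arachidonic acid, 4-methylpent-4-en-1-ol, PhMe2Si–Bpin and (−)-sparteine are taken as commercial, and the terpenoid numbering above is used for all intermediates.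

Step 1
Reactants: 1 (2E,6E)-farnesol
Product: 2 (2E,6E)-farnesyl tert-butyldiphenylsilyl (TBDPS) ether
Conditions: TBDPSCl, imidazole, DMF, 0 °C to rt
Reagents that add atoms: tert-butyl(chloro)diphenylsilane, CC(C)(C)[Si](Cl)(c1ccccc1)c1ccccc1
Why: Imidazole-promoted silylation of a primary allylic alcohol; the bulky, weakly Lewis-basic TBDPS ether is chosen because it has to survive periodic acid, tert-butyllithium and TiCl4 at −78 °C.

Step 2
Reactants: 2 farnesyl TBDPS ether
Product: 4 racemic 10,11-epoxyfarnesyl TBDPS ether, via terminal bromohydrin 3 (not isolated)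
Conditions: NBS, THF–H2O, 0 °C; then K2CO3, MeOH, rt
Reagents that add atoms: water, O
Why: Bromohydrin formation in aqueous medium should take the exposed terminal C10=C11 alkene of the coiled polyene (Markovnikov, OH on the tertiary carbon) and base then closes the epoxide by intramolecular Williamson displacement; the new centre is racemic and is destroyed in step 3.

Step 3
Reactants: 4 10,11-epoxyfarnesyl TBDPS ether
Product: 6 (4E,8E)-10-[(tert-butyldiphenylsilyl)oxy]-4,8-dimethyldeca-4,8-dienal, via 10,11-glycol 5 (not isolated)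
Conditions: H5IO6, THF–Et2O, 0 °C
Reagents that add atoms: none
Why: Periodic acid opens the trisubstituted epoxide and cleaves the glycol in the same pot (Malaprade-type cleavage), which should leave the two internal alkenes and the silyl ether untouched.

Step 4
Reactants: 6 the C10 aldehyde; 7 ethyltriphenylphosphonium iodide
Product: 11 tert-butyl{[(2E,6E,10Z)-11-iodo-3,7-dimethyldodeca-2,6,10-trien-1-yl]oxy}diphenylsilane, via ethylidenetriphenylphosphorane 8 (not isolated), via (1-iodoethyl)triphenylphosphonium iodide 9 (not isolated), via (1-iodoethylidene)triphenylphosphorane 10 (not isolated)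
Conditions: 7, n-BuLi, THF, rt; I2, −78 °C; NaHMDS, −20 °C; 6, −78 °C
Reagents that add atoms: iodine, II
Why: Stork–Zhao-type Wittig olefination with the non-stabilised α-iodo ylide is kinetically selective for iodine cis to the chain, giving the (Z)-2-iodoalkene whose geometry is inverted in step 8; geometric purity matters because it becomes enantiopurity in step 9.

Step 5
Reactants: 12 4-methylpent-4-en-1-ol
Product: 13 4-methylpent-4-en-1-yl N,N-diisopropylcarbamate
Conditions: i-Pr2NCOCl, Et3N, CH2Cl2, reflux
Reagents that add atoms: N,N-diisopropylcarbamoyl chloride, CC(C)N(C(C)C)C(=O)Cl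
Why: Carbamoylation of the primary alcohol installs the group that both directs the lithiation and leaves in the lithiation–borylation.

Step 6
Reactants: 13 the carbamate; 14 (dimethylphenylsilyl)boronic acid pinacol ester
Product: 17 2-{(1R)-1-[dimethyl(phenyl)silyl]-4-methylpent-4-en-1-yl}-4,4,5,5-tetramethyl-1,3,2-dioxaborolane, via lithiated carbamate 15 (not isolated), via silylboronate complex 16 (not isolated)
Conditions: s-BuLi, (−)-sparteine, Et2O, −78 °C; 14, −78 °C; then rt to reflux
Reagents that add atoms: none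
Why: Sparteine-mediated asymmetric α-deprotonation removes the pro-S hydrogen to give configurationally stable (S)-15, which is borylated with retention and then undergoes a stereoinvertive 1,2-metallate shift of silicon with loss of the carbamate (lithiation–borylation), setting C12 as R.

Step 7
Reactants: 17 the α-silyl boronic ester
Product: 18 2-{(1R)-4-chloro-1-[dimethyl(phenyl)silyl]-4-methylpentyl}-4,4,5,5-tetramethyl-1,3,2-dioxaborolane
Conditions: dry HCl (g), CH2Cl2, 0 °C
Reagents that add atoms: hydrogen chloride, Cl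
Why: Ionic Markovnikov hydrochlorination of the only alkene, a 1,1-disubstituted one, is the standard way to tertiary alkyl chlorides; dry HCl at 0 °C should not touch the C–Si, Si–Ph or C–B bonds, and the stereocentre is not involved.

Step 8
Reactants: 11 the (Z)-vinyl iodide; 18 the chloro boronic ester
Product: 22 tert-butyl{[(2E,6E,10E,12S)-15-chloro-12-[dimethyl(phenyl)silyl]-3,7,11,15-tetramethylhexadeca-2,6,10-trien-1-yl]oxy}diphenylsilane, via alkenyllithium 19 (not isolated), via alkenylboronate complex 20 (not isolated), via β-iodoboronic ester 21 (not isolated)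
Conditions: 11, t-BuLi (2 equiv per 11), Et2O, −78 °C; 18, THF, −78 °C; I2, THF, −78 °C; NaOMe, MeOH, −78 °C to rt
Reagents that add atoms: none
Why: Zweifel olefination, in which I/Li exchange keeps the geometry, iodination of 20 triggers migration of the α-silylalkyl group to C11 with retention at C12, and anti B/I elimination inverts the alkene, so the (Z)-iodide should give the (10E)-allylsilane (descriptor now 12S through a change of CIP ranks only), while the tertiary chloride should be inert at −78 °C and over the short methoxide warm-up.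

Step 9
Reactants: 22 the (10E,12S)-allylsilane tertiary chloride
Product: 25 tert-butyl{[(2E,6E)-3,7-dimethyl-9-[(1S)-2,6,6-trimethylcyclohex-2-en-1-yl]nona-2,6-dien-1-yl]oxy}diphenylsilane, via tertiary carbenium ion 23 (not isolated), via β-silyl cyclohexyl cation 24 (not isolated)
Conditions: TiCl4, 2,6-di-tert-butyl-4-methylpyridine, CH2Cl2–hexane, −78 °C, high dilution; quench Et3N–MeOH, −78 °C
Reagents that add atoms: none
Why: TiCl4 ionises only the tertiary C15–Cl bond while the hindered pyridine traps stray protons, C15 is attacked by C10 of the C10=C11–C12(Si) allylsilane to give the C11 cation 24 stabilised by the C12–Si bond, and chloride removes silicon so that the alkene can appear only at C11=C12. The closest known reaction types are the TiCl4-mediated tert-alkylation of allylsilanes by tertiary chlorides (Hosomi–Sakurai-type SE2′, also used to cap tert-chloride/TiCl4 cationic chain ends in the presence of a proton trap) and allylsilane-terminated cation–olefin cyclisation. The ring closes in a chair-like 6-endo-trig mode in which C10 and C11 both become ring atoms, whereas the 5-exo mode would join two fully substituted carbons and give a secondary cation without β-silicon stabilisation. C10 is controlled by C12: only the chair with the C12–Si bond pseudoaxial and parallel to the π system is activated, C15 bonds to the face of C10 anti to silicon, and the E alkene places the C9 chain equatorial, so (10E,12S)-22 should give (S)-C10 while C12 becomes sp2. Selective initiation rests on halophilic activation of the sole C–Cl bond beside a bulky, weakly basic silyl ether, and the stop after one ring rests on desilylation of 24 being faster than attack by the C6=C7 alkene.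

Step 10
Reactants: 25 the cyclised TBDPS ether
Product: 26 (2E,6E)-3,7-dimethyl-9-[(1S)-2,6,6-trimethylcyclohex-2-en-1-yl]nona-2,6-dien-1-ol
Conditions: TBAF, THF, 0 °C to rt; aqueous work-up
Reagents that add atoms: none
Why: Fluoride-induced silyl ether cleavage is driven by the Si–F bond, and no other group in 25 responds to TBAF.

Step 11
Reactants: 26 the diterpenol; 27 arachidonic acid
Product: 28 (2E,6E)-3,7-dimethyl-9-[(1S)-2,6,6-trimethylcyclohex-2-en-1-yl]nona-2,6-dien-1-yl (5Z,8Z,11Z,14Z)-icosa-5,8,11,14-tetraenoate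
Conditions: EDC·HCl, DMAP, CH2Cl2, 0 °C to rt, argon, dark
Reagents that add atoms: none
Why: Steglich-type carbodiimide/DMAP esterification under cold, neutral, oxygen-free conditions should join the primary allylic alcohol to the acid without allylic transposition and without isomerising or autoxidising the skipped (Z)-tetraene.

**Compound list**

1 | (2E,6E)-farnesol | CC(C)=CCC/C(C)=C/CC/C(C)=C/CO | starting material
2 | (2E,6E)-farnesyl TBDPS ether | CC(C)=CCC/C(C)=C/CC/C(C)=C/CO[Si](c1ccccc1)(c1ccccc1)C(C)(C)C | intermediate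
3 | 10-bromo-11-hydroxy-10,11-dihydrofarnesyl TBDPS ether (racemic) | CC(C)(O)C(Br)CC/C(C)=C/CC/C(C)=C/CO[Si](c1ccccc1)(c1ccccc1)C(C)(C)C | intermediate
4 | 10,11-epoxyfarnesyl TBDPS ether (racemic) | CC1(C)OC1CC/C(C)=C/CC/C(C)=C/CO[Si](c1ccccc1)(c1ccccc1)C(C)(C)C | intermediate
5 | 10,11-dihydroxy-10,11-dihydrofarnesyl TBDPS ether (racemic) | CC(C)(O)C(O)CC/C(C)=C/CC/C(C)=C/CO[Si](c1ccccc1)(c1ccccc1)C(C)(C)C | intermediate
6 | (4E,8E)-10-[(tert-butyldiphenylsilyl)oxy]-4,8-dimethyldeca-4,8-dienal | O=CCC/C(C)=C/CC/C(C)=C/CO[Si](c1ccccc1)(c1ccccc1)C(C)(C)C | intermediate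
7 | ethyltriphenylphosphonium iodide | CC[P+](c1ccccc1)(c1ccccc1)c1ccccc1.[I-] | starting material
8 | ethylidenetriphenylphosphorane | CC=P(c1ccccc1)(c1ccccc1)c1ccccc1 | intermediate
9 | (1-iodoethyl)triphenylphosphonium iodide | CC(I)[P+](c1ccccc1)(c1ccccc1)c1ccccc1.[I-] | intermediate
10 | (1-iodoethylidene)triphenylphosphorane | CC(I)=P(c1ccccc1)(c1ccccc1)c1ccccc1 | intermediate
11 | tert-butyl{[(2E,6E,10Z)-11-iodo-3,7-dimethyldodeca-2,6,10-trien-1-yl]oxy}diphenylsilane | C/C(I)=C/CC/C(C)=C/CC/C(C)=C/CO[Si](c1ccccc1)(c1ccccc1)C(C)(C)C | intermediate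
12 | 4-methylpent-4-en-1-ol | C=C(C)CCCO | starting material
13 | 4-methylpent-4-en-1-yl N,N-diisopropylcarbamate | C=C(C)CCCOC(=O)N(C(C)C)C(C)C | intermediate
14 | (dimethylphenylsilyl)boronic acid pinacol ester | C[Si](C)(c1ccccc1)B1OC(C)(C)C(C)(C)O1 | starting material
15 | (S)-1-lithio-4-methylpent-4-en-1-yl N,N-diisopropylcarbamate, (−)-sparteine complex (ligand not drawn) | C=C(C)CC[C@H]([Li])OC(=O)N(C(C)C)C(C)C | intermediate
16 | lithium (S)-silylboronate complex of 15 and 14 | C=C(C)CC[C@H]([B-]1([Si](C)(C)c2ccccc2)OC(C)(C)C(C)(C)O1)OC(=O)N(C(C)C)C(C)C.[Li+] | intermediate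
17 | 2-{(1R)-1-[dimethyl(phenyl)silyl]-4-methylpent-4-en-1-yl}-4,4,5,5-tetramethyl-1,3,2-dioxaborolane | C=C(C)CC[C@H]([Si](C)(C)c1ccccc1)B1OC(C)(C)C(C)(C)O1 | intermediate
18 | 2-{(1R)-4-chloro-1-[dimethyl(phenyl)silyl]-4-methylpentyl}-4,4,5,5-tetramethyl-1,3,2-dioxaborolane | CC(C)(Cl)CC[C@H]([Si](C)(C)c1ccccc1)B1OC(C)(C)C(C)(C)O1 | intermediate
19 | C11-alkenyllithium from 11 (lithium cis to the C9 methylene) | C/C([Li])=C/CC/C(C)=C/CC/C(C)=C/CO[Si](c1ccccc1)(c1ccccc1)C(C)(C)C | intermediate
20 | lithium alkenylboronate complex of 19 and 18 (boron cis to C9) | CC(C)(Cl)CC[C@H]([Si](C)(C)c1ccccc1)[B-]1(/C(C)=C\CC/C(C)=C/CC/C(C)=C/CO[Si](c2ccccc2)(c2ccccc2)C(C)(C)C)OC(C)(C)C(C)(C)O1.[Li+] | intermediate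
21 | β-iodoboronic ester; the (10S,11S,12S) isomer is drawn, and the (10R,11R,12S) isomer from the other alkene face collapses to the same alkene | CC(C)(Cl)CC[C@H]([Si](C)(C)c1ccccc1)[C@@](C)(B1OC(C)(C)C(C)(C)O1)[C@@H](I)CC/C(C)=C/CC/C(C)=C/CO[Si](c1ccccc1)(c1ccccc1)C(C)(C)C | intermediate
22 | tert-butyl{[(2E,6E,10E,12S)-15-chloro-12-[dimethyl(phenyl)silyl]-3,7,11,15-tetramethylhexadeca-2,6,10-trien-1-yl]oxy}diphenylsilane | CC(C)(Cl)CC[C@H]([Si](C)(C)c1ccccc1)/C(C)=C/CC/C(C)=C/CC/C(C)=C/CO[Si](c1ccccc1)(c1ccccc1)C(C)(C)C | intermediate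
23 | C15 tertiary carbenium ion, chlorotitanate ion pair | C[C+](C)CC[C@H]([Si](C)(C)c1ccccc1)/C(C)=C/CC/C(C)=C/CC/C(C)=C/CO[Si](c1ccccc1)(c1ccccc1)C(C)(C)C.Cl[Ti-](Cl)(Cl)(Cl)Cl | intermediate
24 | C11 cyclohexyl cation with axial C12 silyl group cis to H-10, chlorotitanate ion pair | C[C+]1[C@@H]([Si](C)(C)c2ccccc2)CCC(C)(C)[C@@H]1CC/C(C)=C/CC/C(C)=C/CO[Si](c1ccccc1)(c1ccccc1)C(C)(C)C.Cl[Ti-](Cl)(Cl)(Cl)Cl | intermediate
25 | tert-butyl{[(2E,6E)-3,7-dimethyl-9-[(1S)-2,6,6-trimethylcyclohex-2-en-1-yl]nona-2,6-dien-1-yl]oxy}diphenylsilane | CC(C)(C)[Si](c1ccccc1)(c1ccccc1)OC/C=C(\C)CC/C=C(\C)CC[C@@H]1C(C)=CCCC1(C)C | intermediate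
26 | (2E,6E)-3,7-dimethyl-9-[(1S)-2,6,6-trimethylcyclohex-2-en-1-yl]nona-2,6-dien-1-ol | OC/C=C(\C)CC/C=C(\C)CC[C@@H]1C(C)=CCCC1(C)C | intermediate
27 | arachidonic acid | CCCCC/C=C\C/C=C\C/C=C\C/C=C\CCCC(=O)O | starting material
28 | CNP0207506.1, the arachidonate of 26 | CCCCC/C=C\C/C=C\C/C=C\C/C=C\CCCC(=O)OC/C=C(\C)CC/C=C(\C)CC[C@@H]1C(C)=CCCC1(C)C | target

**Step count**

Total step count: 11.
Longest linear sequence: 8 (steps 1–4 and 8–11). The second branch (steps 5–7) joins at step 8.

**Steps most likely to fail**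

1. Step 9.
   - Risk: the allylic silyl ether may ionise in competition with the chloride. The very reactive tertiary cation may lose a proton before capture. It may also be captured from the chair with an in-plane silyl group, which would erode the 1,3-chirality transfer.
   - Fallback: the ring is closed by ring-closing metathesis at C11=C12, with C10 set beforehand under reagent control. It sets out from 6 and comes back at 25.
   - Reduction of 6 with NaBH4 gives the primary alcohol F1, and carbamoylation gives the carbamate F2.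
   - Separately, commercial 2-methylhexa-1,5-diene takes up HCl at its 1,1-disubstituted alkene to give 5-chloro-5-methylhex-1-ene F3. Its Grignard reagent is trapped with isopropoxy-Bpin to give the tertiary boronic ester F4.
   - Lithiation of F2 with s-BuLi/(+)-sparteine, addition of F4 and 1,2-shift of the tertiary alkyl group give the secondary boronic ester F5.
   - Zweifel olefination with isopropenyllithium (I2, NaOMe) gives the metathesis precursor F6 with retention at C10.
   - A second-generation ruthenium carbene closes the six-membered ring between the isopropenyl and butenyl termini. The trisubstituted chain alkenes should stay out of the reaction.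

2. Step 8.
   - Risk: boronate formation between two hindered partners may be sluggish. The tertiary chloride may be lost by elimination under the organolithium/methoxide regime.
   - Fallback: the chloride is introduced after the coupling and by a radical rather than an ionic mechanism. It sets out from 17 (and 11) and comes back at 22, leaving out 18.
   - Alkenyllithium 19 from 11 is combined with chloride-free 17 in the same Zweifel sequence to give the isopropenyl allylsilane F7.
   - Cobalt-catalysed hydrogen-atom-transfer hydrochlorination (TsCl, PhSiH3, EtOH, rt) then adds H–Cl. It is proton-free, so it should spare the allylsilane, and it prefers 1,1-disubstituted over trisubstituted alkenes.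

3. Step 4.
   - Risk: conversion may be low and Z-selectivity imperfect. Any (E)-iodide would end as the (10Z)-allylsilane, which cyclises to the enantiomer.
   - Fallback: it sets out from 6 and comes back at 19.
   - Ramirez dibromo-olefination (CBr4, PPh3, Et3N) gives the 1,1-dibromoalkene F8.
   - Palladium-catalysed trans-selective Negishi mono-methylation (Me2Zn, Pd–DPEphos) replaces the less hindered bromine, the one trans to the chain. This gives the (Z)-2-bromoalkene F9.
   - Br/Li exchange with t-BuLi at −78 °C gives the same alkenyllithium 19.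

**Further compounds**

F1 | step 9 | (4E,8E)-10-[(tert-butyldiphenylsilyl)oxy]-4,8-dimethyldeca-4,8-dien-1-ol | OCCC/C(C)=C/CC/C(C)=C/CO[Si](c1ccccc1)(c1ccccc1)C(C)(C)C
F2 | step 9 | (4E,8E)-10-[(tert-butyldiphenylsilyl)oxy]-4,8-dimethyldeca-4,8-dien-1-yl N,N-diisopropylcarbamate | CC(C)N(C(C)C)C(=O)OCCC/C(C)=C/CC/C(C)=C/CO[Si](c1ccccc1)(c1ccccc1)C(C)(C)C
F3 | step 9 | 5-chloro-5-methylhex-1-ene | C=CCCC(C)(C)Cl
F4 | step 9 | 4,4,5,5-tetramethyl-2-(2-methylhex-5-en-2-yl)-1,3,2-dioxaborolane | C=CCCC(C)(C)B1OC(C)(C)C(C)(C)O1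
F5 | step 9 | tert-butyl{[(2E,6E,10S)-3,7,11,11-tetramethyl-10-(4,4,5,5-tetramethyl-1,3,2-dioxaborolan-2-yl)pentadeca-2,6,14-trien-1-yl]oxy}diphenylsilane | C=CCCC(C)(C)[C@@H](B1OC(C)(C)C(C)(C)O1)CC/C(C)=C/CC/C(C)=C/CO[Si](c1ccccc1)(c1ccccc1)C(C)(C)C
F6 | step 9 | tert-butyl{[(2E,6E,10R)-3,7,11,11-tetramethyl-10-(prop-1-en-2-yl)pentadeca-2,6,14-trien-1-yl]oxy}diphenylsilane | C=CCCC(C)(C)[C@@H](C(C)=C)CC/C(C)=C/CC/C(C)=C/CO[Si](c1ccccc1)(c1ccccc1)C(C)(C)C
F7 | step 8 | tert-butyl{[(2E,6E,10E,12S)-12-[dimethyl(phenyl)silyl]-3,7,11,15-tetramethylhexadeca-2,6,10,15-tetraen-1-yl]oxy}diphenylsilane | C=C(C)CC[C@H]([Si](C)(C)c1ccccc1)/C(C)=C/CC/C(C)=C/CC/C(C)=C/CO[Si](c1ccccc1)(c1ccccc1)C(C)(C)C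
F8 | step 4 | tert-butyl{[(2E,6E)-11,11-dibromo-3,7-dimethylundeca-2,6,10-trien-1-yl]oxy}diphenylsilane | BrC(Br)=CCC/C(C)=C/CC/C(C)=C/CO[Si](c1ccccc1)(c1ccccc1)C(C)(C)C
F9 | step 4 | tert-butyl{[(2E,6E,10Z)-11-bromo-3,7-dimethyldodeca-2,6,10-trien-1-yl]oxy}diphenylsilane | C/C(Br)=C/CC/C(C)=C/CC/C(C)=C/CO[Si](c1ccccc1)(c1ccccc1)C(C)(C)C
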